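**Structural features**

The target 17 is a 3-arylcoumarin: benzene ring A is fused to an α-pyranone (lactone ring C: O1, C2, C3, C4, C4a, C8a), and C3 of that ring is bonded to C1′ of a second benzene, ring B. Ring A has the 1,3,5-trioxygenation of phloroglucinol, but its three oxygens are all different: O5 is a methyl ether, O7 a free phenol, and the oxygen on C8a is O1 of the lactone. Ring B is a resorcinol (hydroxyls on C2′ and C4′) with a 3-methylbut-2-enyl (prenyl) chain on C3′, the carbon between them. There is no stereocentre and no alkene geometry to set, so no stereocentres stand next to one another; the sp3 centre at C3 that appears in 11 to 15 is transient and racemic. The fragile parts are the prenyl group flanked by two phenols (acid closes it to a 2,2-dimethylchroman, oxidants to a chromene), the oxidisable electron-rich phenols, and O2′, which sits ortho to C1′ and would close a five-membered lactone onto C2 if it were free while ring C is formed. The real difficulty is therefore differentiation and not size: three unlike oxygens on ring A, one defined site of C-prenylation on ring B, and the choice of the phenol that closes the lactone. The key step uses the fact that C4a–C5(OMe)–C6–C7(O)–C8 with C8a(=O) of ring A is, atom for atom, C3–C4(OMe)–C5–C6(O1)–CH3 with C2(=O) of 4-methoxy-6-methylpyran-2-one, so the heterocycle stores the C5 methyl ether, the C7 oxygen and the C8a oxygen already told apart. One descriptor is corrected here: the ring-opened chain in which the ester and the ketone arm stay cis across the enol ether double bond has the ester trans to the methoxy group and is therefore (E), not (Z), by the sequence rules.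

**Logic of the disconnections**

17 from 16. The two acetal O–CH2 bonds on O2′ and O4′ are cut last. Both ring B phenols must stay masked through organolithium chemistry, methoxide and an oxidant, and O2′ in particular must be blocked while the lactone closes. Nothing is gained in skeleton, but 16 is robust. The forward step must unmask two phenols beside a prenyl group without protonating its alkene.

16 from 15. The C3=C4 double bond is traced back to a C3–C4 single bond. This puts an sp3 methylene at C4, which is what a conjugate addition can deliver, and it is the oxidation level at which the key step arrives. The forward step must remove two hydrogens from C3 and C4 only, sparing the benzylic, allylic CH2 of the prenyl group. The free O7–H para to C4a is the handle for that selectivity.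

15 from 12 (through 14 and 13). O1–C2 and C8–C8a are cut. Both ring A and the lactone ring disappear, and what remains is a monocyclic heterocycle that already carries the methyl ether, joined to a simple ester. The forward step must open the heterocycle, keep the ester and ketone arms cis, close C8 onto C8a, aromatise, and lactonise through the one phenol that is ortho to the side chain, while O2′ stays protected.

12 from 11. The O–CH3 bond on the future O5 is cut. The free 4-hydroxy heterocycle is needed one step earlier as a carbon nucleophile. It must then be capped, both to fix the C5 methyl ether and to make the ring open to alkoxide. The forward step must methylate the 4-oxygen and not the 2-oxygen.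

11 from 9 and 10. C4–C4a is cut. C4a is the nucleophilic C3 of 10 and C4 is the β-carbon of the acrylate in 9, so this cut separates the ring A precursor from ring B completely and uses 10 as purchased. The forward step needs C-alkylation instead of O-alkylation and an acceptor that does not oligomerise first.

9 from 5 and 6 (through 7 and 8). C3–C1′ is cut. C1′ is ortho to an acetal oxygen and so is available as an aryl anion. Coupling with 6 brings in C2, C3 and the methylene that becomes C4 in one operation, which removes any separate homologation and methylenation. The forward step needs ring metalation to win over deprotonation of the prenyl CH2, and a coupling that tolerates an acrylate.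

5 from 2 and 3 (through 4). The C3′–CH2 bond is cut. The carbon between the two acetal oxygens is the most acidic site of 2, so the prenyl position is fixed by the substrate. The forward step must give the linear allyl product, not the transposed one.

2 from 1. Two O–CH2 bonds are cut. The acetal is chosen because it directs both metalations, survives methoxide, and is removed without hydrogenolysis.

**Other disconnections considered**

Alternative 1: The cut is through ring B itself, along C3′–C4′, C1′–C2′ and C4′–C5′, into the cyclobutenone methyl 2-(4-oxocyclobut-1-en-1-yl)acetate A2 and the siloxyalkyne triisopropyl[(5-methylhex-4-en-1-yn-1-yl)oxy]silane A3. In the forward direction A2 would open thermally (4π) to a vinylketene and add A3 by [2+2] cycloaddition. The resulting 2-vinylcyclobutenone would open again and close by 6π electrocyclisation to methyl 2-[4-hydroxy-3-(3-methylbut-2-enyl)-2-(triisopropylsilyloxy)phenyl]acetate A1.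
- In favour: the prenyl group is placed between the two oxygens by the connectivity of the alkyne alone, no organometallic step is run beside the allylic chain, and O2′ and O4′ emerge differentiated.
- Against: ring B of 17 is only resorcinol substituted at its most acidic carbon, which 5 reaches in two steps. A2 (a 2-alkylcyclobutenone with free C3 and C4 and an enolisable ester arm) and A3 each need a multistep preparation, and A2 is expected to be prone to dimerisation and double-bond migration. The differentiation of O2′ and O4′ is not needed, because both end as free phenols. A1 is still only an arylacetate, so ring A, the lactone and the C3–C4 unit would all remain to be built after protecting-group adjustment and α-methylenation.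
- Comparison: on regiochemical certainty for ring B the two plans are equal. On avoiding a metalation next to the prenyl CH2 the alternative is the better one. On mechanism it is an elegant pericyclic cascade, but it is spent on the easy ring. On step economy the chosen plan is far shorter, and the alternative leaves the real problem, three unlike oxygens on ring A, untouched.

Alternative 2: The cut is through the lactone ring along C8a–O1, C4a–C4, C3=C4 and O1–C2, into three pieces: the aryne precursor [3-methoxy-5-(methoxymethoxy)-2-(trimethylsilyl)phenyl] trifluoromethanesulfonate A5, N,N-dimethylformamide A7 as the donor of C4, and the ring B silyl ketene acetal {2-[2,4-bis(methoxymethoxy)-3-(3-methylbut-2-enyl)phenyl]-1-methoxyethenoxy}trimethylsilane A6. In the forward direction fluoride would release the aryne from A5. The aryne would insert into the C=O bond of A7 through a four-membered adduct that opens to an ortho-quinone methide. A6 would add at the methide carbon, the amino group would be lost, and the phenoxide would acylate on the ester to give 3-[2,4-bis(methoxymethoxy)-3-(3-methylbut-2-enyl)phenyl]-5-methoxy-7-(methoxymethoxy)chromen-2-one A4.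
- In favour: four bonds form in one operation and the coumarin oxidation level is reached directly. The methoxy group next to the aryne bond should send the oxygen to the distal carbon (C8a), so regiocontrol is in principle equal to that of the chosen plan. After the key step only the removal of three acetals remains, one step fewer than after step 6, and on this point the alternative is the better one.
- Against: A5 requires a phloroglucinol whose three oxygens are made different (methyl, acetal, triflate) and then silylated. That is the same differentiation problem that the chosen plan solves with a purchased heterocycle, moved into a reagent synthesis of five or six steps. Three-component aryne couplings have competing channels (a second aryne adding to the quinone methide or to the phenoxide, fluoride desilylating A6 before it is trapped). The valuable ring B piece would thus be committed to a step of uncertain efficiency. A6 itself needs the arylacetate, which is longer to make than 9.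
- Comparison: on structure both plans fix O5, O7 and O1 unambiguously. On mechanism the chosen plan relies on covalent pre-organisation, the alternative on aryne distortion. On step economy the alternative gains one step at the end but loses several in the preparation of A5 and A6.

Alternative 3: The cut is through the lactone ring along C4–C4a and O1–C2, with ring A carried in saturated form: 5-[tert-butyl(dimethyl)silyl]oxycyclohexane-1,3-dione A9 and the enamino ester methyl 2-[2,4-bis(methoxymethoxy)-3-(3-methylbut-2-enyl)phenyl]-3-(dimethylamino)prop-2-enoate A10. In the forward direction C2 of A9 would attack the β-carbon of A10 in an addition–elimination, and the enol oxygen would then acylate on the ester to give racemic 3-[2,4-bis(methoxymethoxy)-3-(3-methylbut-2-enyl)phenyl]-7-[tert-butyl(dimethyl)silyl]oxy-7,8-dihydro-6H-chromene-2,5-dione A8.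
- In favour: A9 is symmetric, so the annulation poses no regiochemical question (equal to the chosen plan). C3=C4 is formed directly, so no lactone dehydrogenation is needed (better than the chosen plan, which needs step 7). The silyl ether keeps O7 distinct from O5.
- Against: ring A of A8 must afterwards lose two hydrogens with an external oxidant in a β-silyloxy ketone, where β-elimination would erase the C7 oxygen altogether, and that oxidant must also spare the prenyl group. The C5 hydroxyl then has to be methylated and the silyl and acetal groups removed. That is about four operations after the key step against two here. A9 and A10 both need separate preparation.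
- Comparison: on structure the differentiation of O5 and O7 is as secure as in the chosen plan. On mechanism the vinylogous substitution and lactonisation is a robust pyranone annulation, but the aromatisation that step 6 gets from tautomerisation alone becomes a redox step at a sensitive stage. On step economy the alternative is longer.

Key step: step 6

Remark on the chemistry: 17 has no stereocentre; 11 to 15 carry one stereocentre at the future C3 and are handled as racemates, because this carbon becomes sp2 in step 7.

**Route**

Step 1
Reactants: 1 resorcinol (benzene-1,3-diol)
Product: 2 1,3-bis(methoxymethoxy)benzene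
Conditions: NaH, MOMCl, DMF, 0 °C to rt
Reagents that add atoms: chloromethyl methyl ether (MOMCl), COCCl
Why: Williamson-type O-alkylation of both phenoxides by the α-chloro ether should give the bis-acetal; the acetal is chosen because it directs ortho-lithiation, is inert to methoxide and needs no hydrogenolysis for removal.

Step 2
Reactants: 2 1,3-bis(methoxymethoxy)benzene; 3 1-bromo-3-methylbut-2-ene
Product: 5 1,3-bis(methoxymethoxy)-2-(3-methylbut-2-enyl)benzene, via C2-lithiated arene 4 (not isolated)
Conditions: n-BuLi, THF, 0 °C to rt; CuI (10 mol %), −30 °C; then 3, −30 °C to rt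
Reagents that add atoms: none
Why: Directed ortho-metalation removes the hydrogen between the two coordinating acetal oxygens, and copper-catalysed allylic substitution of the aryl nucleophile on the primary bromide should give the linear prenyl arene and not the SN2′ isomer.

Step 3
Reactants: 5 1,3-bis(methoxymethoxy)-2-(3-methylbut-2-enyl)benzene; 6 methyl 2-bromoprop-2-enoate
Product: 9 methyl 2-[2,4-bis(methoxymethoxy)-3-(3-methylbut-2-enyl)phenyl]prop-2-enoate, via C4-lithiated arene 7 (not isolated), via arylzinc chloride 8 (not isolated)
Conditions: n-BuLi, TMEDA, THF, 0 °C; ZnCl2, 0 °C to rt; then 6, Pd(PPh3)4 (5 mol %), BHT (cat.), THF, rt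
Reagents that add atoms: none
Why: A second directed ortho-metalation can only occur at C4 or C6, which are equivalent by symmetry; exchange to zinc gives a non-basic aryl nucleophile, and Negishi coupling (oxidative addition of zerovalent palladium into the vinyl C–Br bond, transmetalation, reductive elimination) should form C3–C1′ and deliver the 2-arylacrylate directly.

Step 4
Reactants: 9 methyl 2-[2,4-bis(methoxymethoxy)-3-(3-methylbut-2-enyl)phenyl]prop-2-enoate; 10 4-hydroxy-6-methylpyran-2-one
Product: 11 methyl 2-[2,4-bis(methoxymethoxy)-3-(3-methylbut-2-enyl)phenyl]-3-(4-hydroxy-6-methyl-2-oxopyran-3-yl)propanoate (racemic)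
Conditions: DBU (0.5 equiv), BHT (cat.), MeCN, 60 °C; aq. citric acid work-up
Reagents that add atoms: none
Why: Michael addition: C3 of the vinylogous acid 10 is its soft carbon nucleophile and adds to the acrylate β-carbon (C4–C4a), whereas O-addition is reversible; the new stereocentre at the ester α-carbon forms without control (racemate) and becomes sp2 in step 7.

Step 5
Reactants: 11 methyl 2-[2,4-bis(methoxymethoxy)-3-(3-methylbut-2-enyl)phenyl]-3-(4-hydroxy-6-methyl-2-oxopyran-3-yl)propanoate (racemic)
Product: 12 methyl 2-[2,4-bis(methoxymethoxy)-3-(3-methylbut-2-enyl)phenyl]-3-(4-methoxy-6-methyl-2-oxopyran-3-yl)propanoate (racemic)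
Conditions: Me2SO4, K2CO3, acetone, reflux
Reagents that add atoms: dimethyl sulfate, COS(=O)(=O)OC
Why: O-methylation of the ambident pyranone anion with a hard electrophile in acetone should favour the conjugated 4-methoxy-2-pyranone; K2CO3 is too weak to deprotonate the ester α-CH, so no C-methylation is expected.

Step 6
Reactants: 12 methyl 2-[2,4-bis(methoxymethoxy)-3-(3-methylbut-2-enyl)phenyl]-3-(4-methoxy-6-methyl-2-oxopyran-3-yl)propanoate (racemic)
Product: 15 3-[2,4-bis(methoxymethoxy)-3-(3-methylbut-2-enyl)phenyl]-7-hydroxy-5-methoxychroman-2-one (racemic), via ring-opened keto diester 13 (not isolated), via phenolic methyl ester 14 (not isolated)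
Conditions: NaOMe (4 equiv), MeOH, 65 °C, Ar; AcOH to pH 5–6, evaporate; PPTS (10 mol %), 4 Å MS, toluene, 80 °C
Reagents that add atoms: none
Why: Methoxide adds to the lactone carbonyl of the pyranone (future C8a) and opens the ring by acyl substitution to the methyl ester and methyl ketone 13, in which the enol ether double bond keeps the new ester and the 2-oxopropyl arm cis, the (E) geometry. The methyl ketone enolate (future C8) then attacks that ester carbonyl in a Claisen condensation, a 6-(enolendo)-exo-trig closure, and expels the same methoxide that opened the ring; tautomerisation of the resulting cyclohexadienone to the phenoxide of 14 is irreversible and draws the reversible ring opening and the more stable but unproductive internal enolate through. The closest known reaction type is the alkoxide unravelling of 4-oxygenated 6-methylpyran-2-ones to triketide chains and their Claisen folding to phloroglucinols, the laboratory counterpart of polyketide cyclisation. After neutralisation the C8a hydroxyl of 14 attacks the side-chain ester in a 6-exo-trig acyl substitution, the methanol is taken up by the sieves, and the lactone ring of 15 closes. No stereocentre is created; the one at C3 is racemic, epimerisable under methoxide and removed in step 7. Regioselectivity needs no reagent control: the enol ether oxygen becomes O5 with its methyl group, the ring oxygen becomes the C7 hydroxyl and the carbonyl oxygen becomes the C8a hydroxyl, so the only free phenol ortho to the side chain is on C8a. Chemoselectivity rests on two degenerate exchanges (methoxide on the methyl ester and on the methyl enol ether change nothing) and on the O2′ acetal, which is inert to methoxide and to the buffered acid and so blocks the five-membered lactone from ring B.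

Step 7
Reactants: 15 3-[2,4-bis(methoxymethoxy)-3-(3-methylbut-2-enyl)phenyl]-7-hydroxy-5-methoxychroman-2-one (racemic)
Product: 16 3-[2,4-bis(methoxymethoxy)-3-(3-methylbut-2-enyl)phenyl]-7-hydroxy-5-methoxychromen-2-one
Conditions: DDQ (1.1 equiv), 1,4-dioxane, rt
Reagents that add atoms: none
Why: Quinone dehydrogenation: hydride abstraction at C4, benzylic to ring A and activated by the para C7 hydroxyl and the ortho C5 methoxy group, gives a para-quinone methide, and loss of the acidic C3 proton then gives the conjugated coumarin; the prenyl CH2 sits on the acetal-protected, less activated ring B, so one equivalent of oxidant at room temperature should leave it alone.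

Step 8
Reactants: 16 3-[2,4-bis(methoxymethoxy)-3-(3-methylbut-2-enyl)phenyl]-7-hydroxy-5-methoxychromen-2-one
Product: 17 3-[2,4-dihydroxy-3-(3-methylbut-2-enyl)phenyl]-7-hydroxy-5-methoxychromen-2-one
Conditions: conc. aq. HCl (cat.), MeOH, 40 °C
Reagents that add atoms: none
Why: Acid-catalysed acetal exchange with methanol should release both ring B phenols; dilute acid at moderate temperature is chosen because protonation of the trisubstituted alkene, the entry to chroman formation, needs stronger acid, and the coumarin lactone is stable to these conditions.

**Compound list**

1 | resorcinol (benzene-1,3-diol) | Oc1cccc(O)c1 | starting material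
2 | 1,3-bis(methoxymethoxy)benzene | COCOc1cccc(OCOC)c1 | intermediate
3 | 1-bromo-3-methylbut-2-ene | CC(C)=CCBr | starting material
4 | [2,6-bis(methoxymethoxy)phenyl]lithium | [Li]c1c(OCOC)cccc1OCOC | intermediate
5 | 1,3-bis(methoxymethoxy)-2-(3-methylbut-2-enyl)benzene | COCOc1cccc(OCOC)c1CC=C(C)C | intermediate
6 | methyl 2-bromoprop-2-enoate | COC(=O)C(Br)=C | starting material
7 | [2,4-bis(methoxymethoxy)-3-(3-methylbut-2-enyl)phenyl]lithium | [Li]c1ccc(OCOC)c(CC=C(C)C)c1OCOC | intermediate
8 | chloro[2,4-bis(methoxymethoxy)-3-(3-methylbut-2-enyl)phenyl]zinc | Cl[Zn]c1ccc(OCOC)c(CC=C(C)C)c1OCOC | intermediate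
9 | methyl 2-[2,4-bis(methoxymethoxy)-3-(3-methylbut-2-enyl)phenyl]prop-2-enoate | COC(=O)C(=C)c1ccc(OCOC)c(CC=C(C)C)c1OCOC | intermediate
10 | 4-hydroxy-6-methylpyran-2-one | Cc1cc(O)cc(=O)o1 | starting material
11 | methyl 2-[2,4-bis(methoxymethoxy)-3-(3-methylbut-2-enyl)phenyl]-3-(4-hydroxy-6-methyl-2-oxopyran-3-yl)propanoate (racemic) | COC(=O)C(Cc1c(O)cc(C)oc1=O)c1ccc(OCOC)c(CC=C(C)C)c1OCOC | intermediate
12 | methyl 2-[2,4-bis(methoxymethoxy)-3-(3-methylbut-2-enyl)phenyl]-3-(4-methoxy-6-methyl-2-oxopyran-3-yl)propanoate (racemic) | COC(=O)C(Cc1c(OC)cc(C)oc1=O)c1ccc(OCOC)c(CC=C(C)C)c1OCOC | intermediate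
13 | dimethyl (4E)-2-[2,4-bis(methoxymethoxy)-3-(3-methylbut-2-enyl)phenyl]-4-(1-methoxy-3-oxobutylidene)pentanedioate (racemic) | COC(=O)C(C/C(C(=O)OC)=C(\OC)CC(C)=O)c1ccc(OCOC)c(CC=C(C)C)c1OCOC | intermediate
14 | methyl 2-[2,4-bis(methoxymethoxy)-3-(3-methylbut-2-enyl)phenyl]-3-(2,4-dihydroxy-6-methoxyphenyl)propanoate (racemic) | COC(=O)C(Cc1c(O)cc(O)cc1OC)c1ccc(OCOC)c(CC=C(C)C)c1OCOC | intermediate
15 | 3-[2,4-bis(methoxymethoxy)-3-(3-methylbut-2-enyl)phenyl]-7-hydroxy-5-methoxychroman-2-one (racemic) | COc1cc(O)cc2c1CC(C(=O)O2)c1ccc(OCOC)c(CC=C(C)C)c1OCOC | intermediate
16 | 3-[2,4-bis(methoxymethoxy)-3-(3-methylbut-2-enyl)phenyl]-7-hydroxy-5-methoxychromen-2-one | COc1cc(O)cc2oc(=O)c(-c3ccc(OCOC)c(CC=C(C)C)c3OCOC)cc12 | intermediate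
17 | 3-[2,4-dihydroxy-3-(3-methylbut-2-enyl)phenyl]-7-hydroxy-5-methoxychromen-2-one | COc1cc(O)cc2oc(=O)c(-c3ccc(O)c(CC=C(C)C)c3O)cc12 | target

**Step count and least certain steps**

Total step count: 8. Longest linear sequence: 8 steps (1 to 17); 3, 6 and 10 enter as purchased materials.

Step 6 (key step). The attacked carbonyl is a β-methoxy, α-alkyl enoate ester, hindered and deactivated, so the Claisen closure may be slow. Side processes could then take over: geometric isomerisation of 13 through its dienolate to the isomer whose arms are trans and cannot close, Dieckmann-type acylation of the internal carbanion onto the side-chain ester from that isomer, or retro-Michael loss of the ring B acrylate. In the lactonisation, acid-induced loss of the O2′ acetal would open the way to a five-membered lactone. The fallback leaves the pyranone strategy and builds the lactone ring by a Perkin–Oglialoro condensation, with the ring A oxygens taken from a salicylaldehyde. It sets out from 5 and comes back at 16. 5 would be lithiated as in step 3 and the aryllithium opened onto ethylene oxide to give 2-[2,4-bis(methoxymethoxy)-3-(3-methylbut-2-enyl)phenyl]ethanol F1. Oxidation with TEMPO and PhI(OAc)2 in MeCN–water would give 2-[2,4-bis(methoxymethoxy)-3-(3-methylbut-2-enyl)phenyl]acetic acid F2. Condensation of F2 with purchased 2,4-dihydroxy-6-methoxybenzaldehyde F3 in Ac2O/Et3N at 110 °C should give [3-[2,4-bis(methoxymethoxy)-3-(3-methylbut-2-enyl)phenyl]-5-methoxy-2-oxochromen-7-yl] acetate F4. Methanolysis of the acetate (K2CO3, MeOH, rt) would return 16, and step 8 follows unchanged.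

Step 4. The conjugate addition may stall, because the pyranone anion is a weak nucleophile and the ester enolate formed on addition is high in energy; meanwhile the acrylate can oligomerise, and 11 can cyclise to an enol lactone on work-up. The fallback makes C4–C4a by cross-coupling instead; it sets out from 9 and 10 and comes back at 12, so it also bypasses step 5. Conjugate borylation of 9 (B2pin2, CuCl, NaOt-Bu, DPEphos, MeOH, THF) would give methyl 2-[2,4-bis(methoxymethoxy)-3-(3-methylbut-2-enyl)phenyl]-3-(4,4,5,5-tetramethyl-1,3,2-dioxaborolan-2-yl)propanoate F5. In parallel 10 would be O-methylated (Me2SO4, K2CO3, acetone) to 4-methoxy-6-methylpyran-2-one F6 and brominated at C3 with NBS to 3-bromo-4-methoxy-6-methylpyran-2-one F7. Suzuki–Miyaura coupling of F5 with F7 (Pd(OAc)2, RuPhos, K3PO4, toluene–water, 80 °C) should give 12.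

Step 7. The oxidant may attack at the wrong site: hydride abstraction from the benzylic, allylic CH2 of the prenyl group, or further oxidation of the phenolic ring A. The fallback replaces hydride abstraction by enolate chemistry; it sets out from 15 and comes back at 16. Double deprotonation of 15 (LiHMDS, 2.2 equiv, THF, −78 °C) and selenenylation of the lactone enolate with PhSeCl would give 3-[2,4-bis(methoxymethoxy)-3-(3-methylbut-2-enyl)phenyl]-7-hydroxy-5-methoxy-3-(phenylselanyl)chroman-2-one F8 (racemic). Oxidation (H2O2, pyridine, CH2Cl2, 0 °C) and syn-elimination of the selenoxide towards C4 should give 16.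

Step 8. Once O2′ and O4′ are free, protonation of the prenyl alkene can lead to addition of a neighbouring phenol (2,2-dimethylchroman formation) or of the solvent. The fallback avoids protic acid altogether; it sets out from 16 and comes back at 17. TMSOTf with 2,2′-bipyridyl in MeCN at 0 °C should exchange the aryl acetals for silyl ethers and silylate O7, giving 3-[2,4-bis(trimethylsilyloxy)-3-(3-methylbut-2-enyl)phenyl]-5-methoxy-7-(trimethylsilyloxy)chromen-2-one F9. Neutral hydrolysis (water, or KF in MeOH) would release 17.

Step 3. The coupling partner and the product are both polymerisable acrylates, and any aryllithium left after incomplete transmetalation would add to them; deprotonation at the prenyl CH2 in place of the ring is a second way to lose material. The fallback replaces the cross-coupling by carbonyl chemistry; it sets out from 5 and comes back at 9. The lithiated arene would be added to excess dimethyl oxalate at −78 °C to give methyl 2-[2,4-bis(methoxymethoxy)-3-(3-methylbut-2-enyl)phenyl]-2-oxoacetate F10. Wittig methylenation of the ketone (Ph3PCH3Br, KHMDS, THF, 0 °C) should give 9.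

**Further compounds**

F1 | step 6 | 2-[2,4-bis(methoxymethoxy)-3-(3-methylbut-2-enyl)phenyl]ethanol | OCCc1ccc(OCOC)c(CC=C(C)C)c1OCOC
F2 | step 6 | 2-[2,4-bis(methoxymethoxy)-3-(3-methylbut-2-enyl)phenyl]acetic acid | OC(=O)Cc1ccc(OCOC)c(CC=C(C)C)c1OCOC
F3 | step 6 | 2,4-dihydroxy-6-methoxybenzaldehyde | COc1cc(O)cc(O)c1C=O
F4 | step 6 | [3-[2,4-bis(methoxymethoxy)-3-(3-methylbut-2-enyl)phenyl]-5-methoxy-2-oxochromen-7-yl] acetate | COc1cc(OC(C)=O)cc2oc(=O)c(-c3ccc(OCOC)c(CC=C(C)C)c3OCOC)cc12
F5 | step 4 | methyl 2-[2,4-bis(methoxymethoxy)-3-(3-methylbut-2-enyl)phenyl]-3-(4,4,5,5-tetramethyl-1,3,2-dioxaborolan-2-yl)propanoate (racemic) | COC(=O)C(CB1OC(C)(C)C(C)(C)O1)c1ccc(OCOC)c(CC=C(C)C)c1OCOC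
F6 | step 4 | 4-methoxy-6-methylpyran-2-one | COc1cc(C)oc(=O)c1
F7 | step 4 | 3-bromo-4-methoxy-6-methylpyran-2-one | COc1cc(C)oc(=O)c1Br
F8 | step 7 | 3-[2,4-bis(methoxymethoxy)-3-(3-methylbut-2-enyl)phenyl]-7-hydroxy-5-methoxy-3-(phenylselanyl)chroman-2-one (racemic) | COc1cc(O)cc2c1CC(C(=O)O2)([Se]c1ccccc1)c1ccc(OCOC)c(CC=C(C)C)c1OCOC
F9 | step 8 | 3-[2,4-bis(trimethylsilyloxy)-3-(3-methylbut-2-enyl)phenyl]-5-methoxy-7-(trimethylsilyloxy)chromen-2-one | COc1cc(O[Si](C)(C)C)cc2oc(=O)c(-c3ccc(O[Si](C)(C)C)c(CC=C(C)C)c3O[Si](C)(C)C)cc12
F10 | step 3 | methyl 2-[2,4-bis(methoxymethoxy)-3-(3-methylbut-2-enyl)phenyl]-2-oxoacetate | COC(=O)C(=O)c1ccc(OCOC)c(CC=C(C)C)c1OCOC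
A1 | alternative 1 | methyl 2-[4-hydroxy-3-(3-methylbut-2-enyl)-2-(triisopropylsilyloxy)phenyl]acetate | COC(=O)Cc1ccc(O)c(CC=C(C)C)c1O[Si](C(C)C)(C(C)C)C(C)C
A2 | alternative 1 | methyl 2-(4-oxocyclobut-1-en-1-yl)acetate | COC(=O)CC1=CCC1=O
A3 | alternative 1 | triisopropyl[(5-methylhex-4-en-1-yn-1-yl)oxy]silane | CC(C)=CCC#CO[Si](C(C)C)(C(C)C)C(C)C
A4 | alternative 2 | 3-[2,4-bis(methoxymethoxy)-3-(3-methylbut-2-enyl)phenyl]-5-methoxy-7-(methoxymethoxy)chromen-2-one | COCOc1cc(OC)c2cc(-c3ccc(OCOC)c(CC=C(C)C)c3OCOC)c(=O)oc2c1
A5 | alternative 2 | [3-methoxy-5-(methoxymethoxy)-2-(trimethylsilyl)phenyl] trifluoromethanesulfonate | COCOc1cc(OC)c([Si](C)(C)C)c(OS(=O)(=O)C(F)(F)F)c1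
A6 | alternative 2 | {2-[2,4-bis(methoxymethoxy)-3-(3-methylbut-2-enyl)phenyl]-1-methoxyethenoxy}trimethylsilane | COC(O[Si](C)(C)C)=Cc1ccc(OCOC)c(CC=C(C)C)c1OCOC
A7 | alternative 2 | N,N-dimethylformamide | CN(C)C=O
A8 | alternative 3 | 3-[2,4-bis(methoxymethoxy)-3-(3-methylbut-2-enyl)phenyl]-7-[tert-butyl(dimethyl)silyl]oxy-7,8-dihydro-6H-chromene-2,5-dione (racemic) | O=C1CC(O[Si](C)(C)C(C)(C)C)CC2=C1C=C(c1ccc(OCOC)c(CC=C(C)C)c1OCOC)C(=O)O2
A9 | alternative 3 | 5-[tert-butyl(dimethyl)silyl]oxycyclohexane-1,3-dione | O=C1CC(O[Si](C)(C)C(C)(C)C)CC(=O)C1
A10 | alternative 3 | methyl 2-[2,4-bis(methoxymethoxy)-3-(3-methylbut-2-enyl)phenyl]-3-(dimethylamino)prop-2-enoate | COC(=O)C(=CN(C)C)c1ccc(OCOC)c(CC=C(C)C)c1OCOC
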